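Assumption: the structure to be made fixes the four carbon stereocentres (1R,3R in both isoquinolines) but no axial configuration, so the one configurationally stable axis (ring B to its isoquinoline) is not controlled and both atropo-diastereomers count as the target.

## The problem

The target is a quateraryl built on an unsymmetrical 8,8'-dimethoxy-6,6'-dimethyl-2,2'-binaphthalene-1,1'-diol: ring A carries a tetrahydroisoquinoline at C4 (para to its hydroxyl) and ring B carries the second at C5' (on the methylated ring, ortho to the methyl, para to the methoxy), each through isoquinoline C5. Three biaryl bonds must be made, two at flanked positions, and the two naphthalene halves need different handles although they share one oxygenation pattern. Both nitrogen rings are (1R,3R)-8-hydroxy-1,3-dimethyl-1,2,3,4-tetrahydroisoquinolines, so four stereocentres of two kinds must be set. C3 is a non-benzylic stereocentre that can come from the chiral pool, whereas C1 is benzylic and epimerisable, so C3 can control it either kinetically or thermodynamically (1,3-trans). The free naphthols and phenols are electron-rich and oxidise easily, and the ortho-hydroxybenzylamine at C1 can reopen by retro-Mannich fragmentation, so strong oxidants and hot strong acid must be kept away from late intermediates. The enabling feature is that C1 of each isoquinoline is benzylic, ortho to the C8 phenol (through C8a) and bonded to N2, which is the pattern left when an amine captures the exocyclic carbon of an ortho-quinone methide. This quinone methide is the tautomer of a 2-vinylphenol, so each N2–C1 bond, with its C1 methyl, can be traced to an isomeric open-chain vinylphenol amine without change of oxidation level.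

## Retrosynthesis

**Cut 1, N2–C1 in both nitrogen rings (32 to 31).** Target 32 is opened at both N2–C1 bonds to the bis(2-vinylphenol) diamine 31, an isomer. The neighbouring cuts (C1–C8a by Pictet–Spengler reaction, or C1=N reduction after acylation and cyclodehydration) need an extra two-carbon reagent and a protected or activated ring. This cut removes two rings and two stereocentres and adds no atoms. The forward reaction must add the amine at the internal vinyl carbon, close intramolecularly, and deliver 1,3-trans at equilibrium.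

**Cut 2, protecting groups (31 to 30).** Diamine 31 is released from the tetrakis(MOM) bis(Boc) quateraryl 30 in one acidic operation. MOM is chosen because it is also the directing group that builds the outer arene and it survives the organometallic and cross-coupling steps. Boc keeps the nitrogen inert to bases and palladium.

**Cut 3, the two naphthalene–benzene bonds (30 to 29 and twice 10).** Both outer arenes are identical, so one boronate 10 is coupled twice to the binaphthyl bis-electrophile 29 (triflate at C4 of ring A, bromide at C5' of ring B). Cutting the central bond last would need two different naphthyl–arene halves and would carry the side chain through twice as many steps. The forward reaction is a twofold Suzuki–Miyaura coupling at flanked sites that must tolerate the styrene and the carbamate.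

**Cut 4, the ring A triflate (29 to 28 to 26).** The C4 oxygen of ring A is traced, through naphthol 28 and hydroquinone 27, to the remote carbonyl of the 2-aryl-1,4-naphthoquinone 26. The quinone is a latent triflate that is silent during the central coupling. The forward sequence must tell the exposed C4 hydroxyl from the C1 hydroxyl, which is flanked by the aryl group and hydrogen-bonded to the peri methoxy group.

**Cut 5, the central biaryl bond (26 to 16 and 25).** Bromoquinone 16 is the electrophile and ring B boronate 25 the nucleophile. A vinylogous acyl bromide couples much faster than the flanked bromide that 25 must keep. Quinone 16 comes by O-methylation of bromojuglone 15, the Diels–Alder product of silyl ketene acetal 12 (from ester 11) and dibromoquinone 13. This cycloaddition sets the oxygen pattern and places the bromine at the future biaryl carbon.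

**Cut 6, ring B (25 back to 17).** Boronate 25 comes from iodide 23, its naphthol 22 and naphthol 21. Ring B cannot use the quinone route because its isoquinoline sits on the other ring and C4' bears hydrogen. Naphthol 21 is therefore built by cyclising butenoic acid 19, made from aldehyde 18 and hence from 17. The bromine of 18 serves three times: it forces ring closure ortho to the methoxy group, it screens C4 so that iodination goes to C2, and it is the later handle at C5'.

**Cut 7, the outer arene (10 back to 1).** Boronate 10 comes from bromide 9, aldehyde 8 and aldehyde 7. The formyl group of 7 is placed between the MOM ether and the side chain of carbamate 5 by directed lithiation. Carbamate 5 is made by opening the chiral-pool aziridine 3 with the Grignard reagent of MOM ether 2, from 3-bromophenol 1. This gives the (R)-2-aminopropyl chain in one step. Bromination is done on the aldehyde, before the alkene exists.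

## Roads not taken

Ring A is numbered below as in the name of 32: C1 bears the hydroxyl, C2 the ring B naphthyl, C4 the isoquinoline, C6 the methyl and C8 the methoxy group.

**Alternative 1:** ring A is cut at the C8–C8a bond, and behind it at the C5=C6 bond of a Stobbe olefin, back to the teraryl half-ester A2, which already carries both finished, benzylated isoquinolines. In the forward direction the E half-ester A2 is heated with acetic anhydride and NaOAc. Its mixed anhydride cyclises through a dienylketene onto C8a and gives the naphthyl acetate A1.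
- Merits: the cyclisation is classical and has only one free ortho position to attack. All four stereocentres are set beforehand by established isoquinoline chemistry. In this respect it is safer than the chosen plan, whose C1 centres rest on an untested equilibration.
- Weak points: A1 carries an acetate at C8 and an ester at C6 of ring A. Acetate-to-methyl ether exchange, ester-to-methyl reduction and a sixfold debenzylation follow the key step. A2 is a long linear construct with two nitrogen rings made early.
- Comparison: the chosen plan sets against the safer stereochemistry a key step that is the last step, adds no atoms, and uses one outer fragment twice.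

**Alternative 2:** both isoquinoline benzene rings are cut into alkynes. In the forward direction each nitrogen-tethered 1,7-diyne of the bis-diyne A4 combines with acetylene under CpCo(CO)2. This forms C4a–C8a, C5–C6 and C7–C8 at each end and gives the bis(boronate) A3.
- Merits: six C–C bonds and four rings form in one operation, more than any other plan. C1 is fixed before the key step as a propargylic amine centre, so no equilibrium is needed.
- Weak points: cross-trimerisation with acetylene must beat homotrimerisation at two hindered naphthyl alkynes at once. The two stereocentres flanking nitrogen still have to be made, only earlier. A3 then needs boronate oxidation, Boc removal and debenzylation.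
- Comparison: the chosen plan offers less bond formation in its key step but precedented steps up to it and none after it.

**Alternative 3:** ring A is cut at C3–C4 and C1–C2. In the forward direction the diarylmethyl anion of benzoate A6 (LiN(iPr)2) adds to vinyl sulfoxide A7, and the resulting carbanion attacks the ester. Loss of benzenesulfenic acid gives naphthol A5.
- Merits: the two halves are joined while ring A is formed, regiospecifically and with the C1 hydroxyl of ring A free. No hydroquinone has to be differentiated, which is better than steps 16 to 18 of the chosen route.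
- Weak points: a hindered diarylmethyl anion must add to a 1,1-disubstituted vinyl sulfoxide and then acylate an ester flanked by a methoxy group. Both partners already contain a complete N-benzyl isoquinoline, so two long linear sequences precede the union, and debenzylation follows.
- Comparison: the chosen plan has simpler fragments and postpones both nitrogen rings to the final isomerisation, at the price of the selective triflation.

Key step: step 21

## Route

Step 1
Reactants: 1 3-bromophenol
Product: 2 1-bromo-3-(methoxymethoxy)benzene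
Conditions: MOMCl, iPr2NEt, CH2Cl2, 0 °C to rt
Reagents that add atoms: chloromethyl methyl ether, COCCl
Why: O-alkylation of the phenol to its MOM ether; the group is put on first because it later directs the lithiation of step 3.

Step 2
Reactants: 2 1-bromo-3-(methoxymethoxy)benzene; 3 tert-butyl (2R)-2-methylaziridine-1-carboxylate
Product: 5 tert-butyl N-[(2R)-1-[3-(methoxymethoxy)phenyl]propan-2-yl]carbamate, via aryl Grignard reagent 4 (not isolated)
Conditions: Mg, THF, 40 °C; then 3, CuBr·SMe2 (10 mol %), THF, −30 to 0 °C; H2O
Reagents that add atoms: none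
Why: Grignard formation, then CuBr·SMe2-catalysed SN2 opening of the N-Boc aziridine at its unsubstituted carbon; the stereocentre of 3 is not touched, so its (R) configuration becomes C3 of the isoquinoline.

Step 3
Reactants: 5 tert-butyl N-[(2R)-1-[3-(methoxymethoxy)phenyl]propan-2-yl]carbamate
Product: 7 tert-butyl N-[(2R)-1-[2-formyl-3-(methoxymethoxy)phenyl]propan-2-yl]carbamate, via dilithiated carbamate 6 (not isolated)
Conditions: s-BuLi (2.4 equiv), TMEDA, THF, −78 to −40 °C; DMF, −78 °C to rt; H2O
Reagents that add atoms: N,N-dimethylformamide, CN(C)C=O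
Why: Directed ortho-metalation: after N–H deprotonation, s-BuLi removes the ring proton flanked by the MOM ether and the carbamate-bearing chain, the site activated by both groups, and DMF formylates the aryllithium.

Step 4
Reactants: 7 tert-butyl N-[(2R)-1-[2-formyl-3-(methoxymethoxy)phenyl]propan-2-yl]carbamate
Product: 8 tert-butyl N-[(2R)-1-[6-bromo-2-formyl-3-(methoxymethoxy)phenyl]propan-2-yl]carbamate
Conditions: NBS, MeCN, 0 °C to rt, dark
Reagents that add atoms: N-bromosuccinimide, O=C1CCC(=O)N1Br
Why: Electrophilic aromatic bromination at the position para to the MOM ether, ortho to the alkyl chain and meta to the formyl group, which all three substituents favour; it is done before the alkene is present.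

Step 5
Reactants: 8 tert-butyl N-[(2R)-1-[6-bromo-2-formyl-3-(methoxymethoxy)phenyl]propan-2-yl]carbamate
Product: 9 tert-butyl N-[(2R)-1-[6-bromo-2-ethenyl-3-(methoxymethoxy)phenyl]propan-2-yl]carbamate
Conditions: Ph3PCH3Br, KOtBu (2.5 equiv), THF, 0 °C to rt
Reagents that add atoms: methyltriphenylphosphonium bromide, C[P+](c1ccccc1)(c1ccccc1)c1ccccc1.[Br-]
Why: Wittig methylenation of a non-enolisable aldehyde; excess ylide covers the carbamate N–H and any cyclic N-Boc hemiaminal tautomer, which reopens under base.

Step 6
Reactants: 9 tert-butyl N-[(2R)-1-[6-bromo-2-ethenyl-3-(methoxymethoxy)phenyl]propan-2-yl]carbamate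
Product: 10 tert-butyl N-[(2R)-1-[2-ethenyl-3-(methoxymethoxy)-6-(4,4,5,5-tetramethyl-1,3,2-dioxaborolan-2-yl)phenyl]propan-2-yl]carbamate
Conditions: B2pin2, PdCl2(dppf) (5 mol %), KOAc, dioxane, 85 °C
Reagents that add atoms: bis(pinacolato)diboron, CC1(C)OB(B2OC(C)(C)C(C)(C)O2)OC1(C)C
Why: Miyaura borylation of the aryl bromide; the weak base KOAc suppresses biaryl homocoupling, and the protected styrene and carbamate are inert.

Step 7
Reactants: 11 methyl 3-methylbut-2-enoate
Product: 12 [(1-methoxy-3-methylbuta-1,3-dien-1-yl)oxy]trimethylsilane (E/Z mixture)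
Conditions: LiN(iPr)2, THF, −78 °C; Me3SiCl, −78 °C to rt
Reagents that add atoms: chlorotrimethylsilane, C[Si](C)(C)Cl
Why: γ-Deprotonation of the unsaturated ester and O-silylation of the extended enolate give the vinylketene silyl acetal, a standard electron-rich diene.

Step 8
Reactants: 12 [(1-methoxy-3-methylbuta-1,3-dien-1-yl)oxy]trimethylsilane; 13 2,6-dibromo-1,4-benzoquinone
Product: 15 2-bromo-8-hydroxy-6-methylnaphthalene-1,4-dione, via Diels–Alder cycloadduct 14 (not isolated)
Conditions: toluene, −30 °C to rt; then SiO2 or 1 M HCl, THF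
Reagents that add atoms: none
Why: Regioselective Diels–Alder reaction: the nucleophilic CH2 terminus of the diene bonds to the unsubstituted quinone carbon, so the acetal carbon ends next to a brominated carbon. Loss of HBr and methanol aromatises the new ring and leaves the hydroxyl peri to the carbonyl that is still flanked by bromine.

Step 9
Reactants: 15 2-bromo-8-hydroxy-6-methylnaphthalene-1,4-dione
Product: 16 2-bromo-8-methoxy-6-methylnaphthalene-1,4-dione
Conditions: MeI, Ag2O, CH2Cl2, rt, dark
Reagents that add atoms: iodomethane, CI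
Why: O-Methylation of the chelated peri hydroxyl with MeI/Ag2O, neutral conditions that spare the base-sensitive bromoquinone.

Step 10
Reactants: 17 3-methoxy-5-methylbenzaldehyde
Product: 18 2-bromo-5-methoxy-3-methylbenzaldehyde
Conditions: Br2, AcOH, rt
Reagents that add atoms: bromine, BrBr
Why: Electrophilic aromatic bromination para to the methoxy group, as in the bromination of 3-methoxybenzaldehyde; the bromine blocks this position for step 12 and is the later coupling handle.

Step 11
Reactants: 18 2-bromo-5-methoxy-3-methylbenzaldehyde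
Product: 19 (3E)-4-(2-bromo-5-methoxy-3-methylphenyl)but-3-enoic acid (E drawn; E/Z mixture used)
Conditions: Ph3P(CH2)2CO2H Br, KOtBu (2.2 equiv), THF, 0 °C to rt; HCl (aq)
Reagents that add atoms: (2-carboxyethyl)triphenylphosphonium bromide, OC(=O)CC[P+](c1ccccc1)(c1ccccc1)c1ccccc1.[Br-]
Why: Wittig reaction with the carboxylate-bearing ylide gives the β,γ-unsaturated acid; the alkene geometry does not matter because the conditions of step 12 equilibrate it.

Step 12
Reactants: 19 (3E)-4-(2-bromo-5-methoxy-3-methylphenyl)but-3-enoic acid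
Product: 21 5-bromo-8-methoxy-6-methylnaphthalen-1-ol, via naphthyl acetate 20 (not isolated)
Conditions: Ac2O, NaOAc, 140 °C; then K2CO3, MeOH, rt
Reagents that add atoms: none
Why: Classical naphthol synthesis: the mixed anhydride cyclises (intramolecular Friedel–Crafts acylation or ketene electrocyclisation) onto the only free ortho position, which is ortho to the methoxy group because bromine holds the other. The resulting naphthyl acetate is methanolysed in the same operation.

Step 13
Reactants: 21 5-bromo-8-methoxy-6-methylnaphthalen-1-ol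
Product: 22 5-bromo-2-iodo-8-methoxy-6-methylnaphthalen-1-ol
Conditions: NIS, MeCN/CH2Cl2, 0 °C to rt, dark
Reagents that add atoms: N-iodosuccinimide, O=C1CCC(=O)N1I
Why: Electrophilic iodination of the naphthol; the para position C4 is screened by the peri bromine at C5, so substitution occurs at C2, ortho to the hydroxyl.

Step 14
Reactants: 22 5-bromo-2-iodo-8-methoxy-6-methylnaphthalen-1-ol
Product: 23 5-bromo-2-iodo-8-methoxy-1-(methoxymethoxy)-6-methylnaphthalene
Conditions: NaH, DMF, 0 °C; MOMCl, 0 °C to rt
Reagents that add atoms: chloromethyl methyl ether, COCCl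
Why: Etherification of the sodium naphtholate; the MOM ether protects the hydroxyl through the organometallic and coupling steps and assists the exchange of step 15.

Step 15
Reactants: 23 5-bromo-2-iodo-8-methoxy-1-(methoxymethoxy)-6-methylnaphthalene
Product: 25 2-[5-bromo-8-methoxy-1-(methoxymethoxy)-6-methylnaphthalen-2-yl]-4,4,5,5-tetramethyl-1,3,2-dioxaborolane, via arylmagnesium chloride 24 (not isolated)
Conditions: iPrMgCl·LiCl, THF, −40 °C; iPrOBpin, −40 °C to rt; H2O
Reagents that add atoms: 2-isopropoxy-4,4,5,5-tetramethyl-1,3,2-dioxaborolane, CC(C)OB1OC(C)(C)C(C)(C)O1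
Why: Iodine–magnesium exchange is fast at the iodide ortho to the chelating MOM ether and leaves the hindered, electron-rich bromide alone; the arylmagnesium is trapped by the borate ester.

Step 16
Reactants: 16 2-bromo-8-methoxy-6-methylnaphthalene-1,4-dione; 25 2-[5-bromo-8-methoxy-1-(methoxymethoxy)-6-methylnaphthalen-2-yl]-4,4,5,5-tetramethyl-1,3,2-dioxaborolane
Product: 26 2-[5-bromo-8-methoxy-1-(methoxymethoxy)-6-methylnaphthalen-2-yl]-8-methoxy-6-methylnaphthalene-1,4-dione
Conditions: PdCl2(dppf) (5 mol %), K3PO4, dioxane/H2O, 60 °C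
Reagents that add atoms: none
Why: Suzuki–Miyaura coupling; oxidative addition of zerovalent palladium into the vinylogous acyl bromide of the quinone is far faster than into the doubly flanked, electron-rich aryl bromide of 25, which survives.

Step 17
Reactants: 26 2-[5-bromo-8-methoxy-1-(methoxymethoxy)-6-methylnaphthalen-2-yl]-8-methoxy-6-methylnaphthalene-1,4-dione
Product: 28 5'-bromo-1-hydroxy-8,8'-dimethoxy-1'-(methoxymethoxy)-6,6'-dimethyl-[2,2'-binaphthalen]-4-yl trifluoromethanesulfonate, via hydroquinone 27 (not isolated)
Conditions: Na2S2O4, EtOAc/H2O, rt, Ar; then PhNTf2, Et3N, CH2Cl2, 0 °C to rt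
Reagents that add atoms: N-phenylbis(trifluoromethanesulfonimide), O=S(=O)(N(c1ccccc1)S(=O)(=O)C(F)(F)F)C(F)(F)F
Why: Na2S2O4 reduction to the hydroquinone, then sulfonylation; the C1 hydroxyl is flanked by the aryl group and hydrogen-bonded to the peri methoxy group, so the exposed, more acidic C4 hydroxyl is triflated selectively.

Step 18
Reactants: 28 5'-bromo-1-hydroxy-8,8'-dimethoxy-1'-(methoxymethoxy)-6,6'-dimethyl-[2,2'-binaphthalen]-4-yl trifluoromethanesulfonate
Product: 29 5'-bromo-8,8'-dimethoxy-1,1'-bis(methoxymethoxy)-6,6'-dimethyl-[2,2'-binaphthalen]-4-yl trifluoromethanesulfonate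
Conditions: NaH, DMF, 0 °C; MOMCl, 0 °C to rt
Reagents that add atoms: chloromethyl methyl ether, COCCl
Why: Etherification of the remaining hindered naphthol as its sodium salt; protection prevents triflyl transfer and oxidation during the coupling.

Step 19
Reactants: 29 5'-bromo-8,8'-dimethoxy-1,1'-bis(methoxymethoxy)-6,6'-dimethyl-[2,2'-binaphthalen]-4-yl trifluoromethanesulfonate; 10 tert-butyl N-[(2R)-1-[2-ethenyl-3-(methoxymethoxy)-6-(4,4,5,5-tetramethyl-1,3,2-dioxaborolan-2-yl)phenyl]propan-2-yl]carbamate (2.6 equiv)
Product: 30 4,5'-bis{2-[(2R)-2-(tert-butoxycarbonylamino)propyl]-3-ethenyl-4-(methoxymethoxy)phenyl}-8,8'-dimethoxy-1,1'-bis(methoxymethoxy)-6,6'-dimethyl-2,2'-binaphthalene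
Conditions: Pd(OAc)2 (10 mol %), SPhos (20 mol %), K3PO4, toluene/H2O, 95 °C
Reagents that add atoms: none
Why: Twofold Suzuki–Miyaura coupling; the bulky electron-rich biarylphosphine promotes oxidative addition at both the triflate and the flanked bromide and transmetalation of the ortho-substituted boronate, which outruns Heck reaction of the styrene.

Step 20
Reactants: 30 4,5'-bis{2-[(2R)-2-(tert-butoxycarbonylamino)propyl]-3-ethenyl-4-(methoxymethoxy)phenyl}-8,8'-dimethoxy-1,1'-bis(methoxymethoxy)-6,6'-dimethyl-2,2'-binaphthalene
Product: 31 4,5'-bis{2-[(2R)-2-aminopropyl]-3-ethenyl-4-hydroxyphenyl}-8,8'-dimethoxy-6,6'-dimethyl-[2,2'-binaphthalene]-1,1'-diol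
Conditions: HCl (2 M) in MeOH/THF, 0 °C to rt, Ar; degassed NaHCO3 (aq); used at once
Reagents that add atoms: none
Why: Acidic cleavage of four MOM acetals and two Boc carbamates in one operation. Methanol turns the methoxymethyl cations into dimethoxymethane, so no formaldehyde equivalent meets the amines, which stay protonated; the low temperature keeps the vinylphenol from ionising.

Step 21
Reactants: 31 4,5'-bis{2-[(2R)-2-aminopropyl]-3-ethenyl-4-hydroxyphenyl}-8,8'-dimethoxy-6,6'-dimethyl-[2,2'-binaphthalene]-1,1'-diol
Product: 32 4,5'-bis[(1R,3R)-8-hydroxy-1,3-dimethyl-1,2,3,4-tetrahydroisoquinolin-5-yl]-8,8'-dimethoxy-6,6'-dimethyl-[2,2'-binaphthalene]-1,1'-diol (CNP0077060.1)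
Conditions: (PhO)2P(O)OH (0.5 equiv per NH2), degassed (CF3)2CHOH, 2 mM, 70 °C, Ar, dark; NaHCO3 (aq)
Reagents that add atoms: none
Why: Proposed new method: a proton from the ammonium phosphate ion pair or from the phenol adds to the terminal carbon of each vinyl group and gives the ortho-quinone methide (O-protonated, the ortho-hydroxy-stabilised benzylic cation); the neighbouring free amine adds to its exocyclic carbon and the phenol rearomatises, forming N2–C1 and the C1 methyl group. The closest known reaction type is the acid-catalysed Markovnikov addition of nitrogen, oxygen, sulfur and carbon nucleophiles to 2-vinylphenols through ortho-quinone methides; an intramolecular version with a free primary amine that closes a tetrahydroisoquinoline has not been described. Each nitrogen ring closes 6-endo-trig onto the exocyclic C8a=C1 bond of its quinone methide (6-exo relative to the original vinyl group), the only ring size the tether allows for attack at the electrophilic carbon. C3 is (R) from aziridine 3 and takes no part; C1 is set under thermodynamic control by C3 and the C8 oxygen, because the ortho-hydroxybenzylamine can reopen to the quinone methide (retro-Mannich) and reclose until the 1,3-trans isomer predominates, with the C1 methyl pseudoaxial away from the peri C8 hydroxyl and the C3 methyl pseudoequatorial. Half an equivalent of acid per nitrogen keeps both a proton donor and a free amine present, and hexafluoroisopropanol stabilises the polar intermediates without adding irreversibly. The step needs nitrogen over oxygen or carbon attack, intramolecular over intermolecular capture, and Markovnikov regiochemistry; the first two are secured by the proximity of the amine at high dilution under argon, the third by the quinone methide itself.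

## Compound list

1 | 3-bromophenol | Oc1cccc(Br)c1 | starting material
2 | 1-bromo-3-(methoxymethoxy)benzene | COCOc1cccc(Br)c1 | intermediate
3 | tert-butyl (2R)-2-methylaziridine-1-carboxylate | C[C@@H]1CN1C(=O)OC(C)(C)C | starting material
4 | [3-(methoxymethoxy)phenyl]magnesium bromide | COCOc1cccc([Mg]Br)c1 | intermediate (not isolated)
5 | tert-butyl N-[(2R)-1-[3-(methoxymethoxy)phenyl]propan-2-yl]carbamate | COCOc1cccc(C[C@@H](C)NC(=O)OC(C)(C)C)c1 | intermediate
6 | N,2-dilithio derivative of 5 (aryllithium between the MOM ether and the side chain) | [Li]c1c(OCOC)cccc1C[C@@H](C)N([Li])C(=O)OC(C)(C)C | intermediate (not isolated)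
7 | tert-butyl N-[(2R)-1-[2-formyl-3-(methoxymethoxy)phenyl]propan-2-yl]carbamate | O=Cc1c(OCOC)cccc1C[C@@H](C)NC(=O)OC(C)(C)C | intermediate
8 | tert-butyl N-[(2R)-1-[6-bromo-2-formyl-3-(methoxymethoxy)phenyl]propan-2-yl]carbamate | O=Cc1c(OCOC)ccc(Br)c1C[C@@H](C)NC(=O)OC(C)(C)C | intermediate
9 | tert-butyl N-[(2R)-1-[6-bromo-2-ethenyl-3-(methoxymethoxy)phenyl]propan-2-yl]carbamate | C=Cc1c(OCOC)ccc(Br)c1C[C@@H](C)NC(=O)OC(C)(C)C | intermediate
10 | tert-butyl N-[(2R)-1-[2-ethenyl-3-(methoxymethoxy)-6-(4,4,5,5-tetramethyl-1,3,2-dioxaborolan-2-yl)phenyl]propan-2-yl]carbamate | C=Cc1c(OCOC)ccc(B2OC(C)(C)C(C)(C)O2)c1C[C@@H](C)NC(=O)OC(C)(C)C | intermediate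
11 | methyl 3-methylbut-2-enoate | COC(=O)C=C(C)C | starting material
12 | [(1-methoxy-3-methylbuta-1,3-dien-1-yl)oxy]trimethylsilane (E/Z mixture) | COC(O[Si](C)(C)C)=CC(C)=C | intermediate
13 | 2,6-dibromo-1,4-benzoquinone | O=C1C=C(Br)C(=O)C(Br)=C1 | starting material
14 | 2,8a-dibromo-8-methoxy-6-methyl-8-[(trimethylsilyl)oxy]-4a,5,8,8a-tetrahydronaphthalene-1,4-dione | O=C1C=C(Br)C(=O)C2(Br)C1CC(C)=CC2(OC)O[Si](C)(C)C | intermediate (not isolated)
15 | 2-bromo-8-hydroxy-6-methylnaphthalene-1,4-dione | O=C1C(Br)=CC(=O)c2cc(C)cc(O)c21 | intermediate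
16 | 2-bromo-8-methoxy-6-methylnaphthalene-1,4-dione | COc1cc(C)cc2c1C(=O)C(Br)=CC2=O | intermediate
17 | 3-methoxy-5-methylbenzaldehyde | COc1cc(C)cc(C=O)c1 | starting material
18 | 2-bromo-5-methoxy-3-methylbenzaldehyde | COc1cc(C)c(Br)c(C=O)c1 | intermediate
19 | (3E)-4-(2-bromo-5-methoxy-3-methylphenyl)but-3-enoic acid | COc1cc(C)c(Br)c(/C=C/CC(=O)O)c1 | intermediate
20 | 5-bromo-8-methoxy-6-methylnaphthalen-1-yl acetate | CC(=O)Oc1cccc2c(Br)c(C)cc(OC)c12 | intermediate (not isolated)
21 | 5-bromo-8-methoxy-6-methylnaphthalen-1-ol | COc1cc(C)c(Br)c2cccc(O)c12 | intermediate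
22 | 5-bromo-2-iodo-8-methoxy-6-methylnaphthalen-1-ol | COc1cc(C)c(Br)c2ccc(I)c(O)c12 | intermediate
23 | 5-bromo-2-iodo-8-methoxy-1-(methoxymethoxy)-6-methylnaphthalene | COCOc1c(I)ccc2c(Br)c(C)cc(OC)c12 | intermediate
24 | [5-bromo-8-methoxy-1-(methoxymethoxy)-6-methylnaphthalen-2-yl]magnesium chloride | COCOc1c([Mg]Cl)ccc2c(Br)c(C)cc(OC)c12 | intermediate (not isolated)
25 | 2-[5-bromo-8-methoxy-1-(methoxymethoxy)-6-methylnaphthalen-2-yl]-4,4,5,5-tetramethyl-1,3,2-dioxaborolane | COCOc1c(B3OC(C)(C)C(C)(C)O3)ccc2c(Br)c(C)cc(OC)c12 | intermediate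
26 | 2-[5-bromo-8-methoxy-1-(methoxymethoxy)-6-methylnaphthalen-2-yl]-8-methoxy-6-methylnaphthalene-1,4-dione | COCOc1c(C3=CC(=O)c4cc(C)cc(OC)c4C3=O)ccc2c(Br)c(C)cc(OC)c12 | intermediate
27 | 5'-bromo-8,8'-dimethoxy-1'-(methoxymethoxy)-6,6'-dimethyl-[2,2'-binaphthalene]-1,4-diol | COCOc1c(-c3cc(O)c4cc(C)cc(OC)c4c3O)ccc2c(Br)c(C)cc(OC)c12 | intermediate (not isolated)
28 | 5'-bromo-1-hydroxy-8,8'-dimethoxy-1'-(methoxymethoxy)-6,6'-dimethyl-[2,2'-binaphthalen]-4-yl trifluoromethanesulfonate | COCOc1c(-c3cc(OS(=O)(=O)C(F)(F)F)c4cc(C)cc(OC)c4c3O)ccc2c(Br)c(C)cc(OC)c12 | intermediate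
29 | 5'-bromo-8,8'-dimethoxy-1,1'-bis(methoxymethoxy)-6,6'-dimethyl-[2,2'-binaphthalen]-4-yl trifluoromethanesulfonate | COCOc1c(-c3cc(OS(=O)(=O)C(F)(F)F)c4cc(C)cc(OC)c4c3OCOC)ccc2c(Br)c(C)cc(OC)c12 | intermediate
30 | 4,5'-bis{2-[(2R)-2-(tert-butoxycarbonylamino)propyl]-3-ethenyl-4-(methoxymethoxy)phenyl}-8,8'-dimethoxy-1,1'-bis(methoxymethoxy)-6,6'-dimethyl-2,2'-binaphthalene | COCOc1c(-c3cc(-c5ccc(OCOC)c(C=C)c5C[C@@H](C)NC(=O)OC(C)(C)C)c4cc(C)cc(OC)c4c3OCOC)ccc2c(-c3ccc(OCOC)c(C=C)c3C[C@@H](C)NC(=O)OC(C)(C)C)c(C)cc(OC)c12 | intermediate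
31 | 4,5'-bis{2-[(2R)-2-aminopropyl]-3-ethenyl-4-hydroxyphenyl}-8,8'-dimethoxy-6,6'-dimethyl-[2,2'-binaphthalene]-1,1'-diol | COc1cc(C)cc2c(-c3ccc(O)c(C=C)c3C[C@@H](C)N)cc(-c3ccc4c(-c5ccc(O)c(C=C)c5C[C@@H](C)N)c(C)cc(OC)c4c3O)c(O)c12 | intermediate (key-step precursor)
32 | 4,5'-bis[(1R,3R)-8-hydroxy-1,3-dimethyl-1,2,3,4-tetrahydroisoquinolin-5-yl]-8,8'-dimethoxy-6,6'-dimethyl-[2,2'-binaphthalene]-1,1'-diol | COc1cc(C)cc2c(-c3ccc(O)c4c3C[C@@H](C)N[C@@H]4C)cc(-c3ccc4c(-c5ccc(O)c6c5C[C@@H](C)N[C@@H]6C)c(C)cc(OC)c4c3O)c(O)c12 | target

## Step count and risks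

Total: 21 steps. Longest linear sequence: 12 steps (17 to 32, steps 10 to 21).

**Step 21 (key step).**
- What may go wrong: the basic amines may buffer the acid so that protonation of the vinyl terminus stalls. The quinone methide may be captured intermolecularly (O- or C-alkylation of a naphthol, hetero-Diels–Alder dimerisation with a second vinylphenol). Equilibration at C1 may be too slow or the trans preference too small, giving poor diastereoselectivity. The free naphthols may oxidise in air.
- Fallback (known reactions only): it sets out from 30 and rejoins the route at 32. Wacker oxidation of both styrenes (PdCl2, CuCl, O2, DMF/H2O) would give the bis(aryl methyl ketone) F1. Thermolysis of the Boc groups in hot trifluoroethanol frees the amines, which condense with the neighbouring acetyl groups to the MOM-protected bis(1,3-dimethyl-3,4-dihydroisoquinoline) F2. Reduction of the cyclic imines with LiAlH4/AlMe3, the established 1,3-trans-selective reduction of 8-alkoxy-1,3-dimethyl-3,4-dihydroisoquinolines, would give the tetrakis(MOM) ether of the target F3, and HCl in methanol then releases 32.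

**Step 20.**
- What may go wrong: the liberated vinylphenol may ionise early in acid (solvent addition, dimerisation), and the electron-rich product may oxidise during isolation.
- Fallback: it sets out from 30 and rejoins at 32. The ionisation is made deliberate: HCl in methanol at 50 °C removes all six protecting groups and adds methanol in the Markovnikov sense, giving the bis(1-methoxyethyl)phenol diamine F4 (mixture at the benzylic carbons), a storable masked quinone methide. Its free base, heated under the conditions of step 21, loses methanol and cyclises to 32.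

**Step 19.**
- What may go wrong: the second coupling at the flanked ring B bromide may stay incomplete, the ortho-substituted boronate may protodeboronate, and the styrene may be consumed in Heck-type reactions.
- Fallback: it sets out from 29 (with bromide 9) and rejoins at 30. The polarity is reversed: Miyaura borylation of both electrophilic sites (B2pin2, PdCl2(dppf), KOAc) gives the binaphthyl bis(boronate) F5, which is coupled twice with 9 (Pd(OAc)2, SPhos, K3PO4).

**Step 3.**
- What may go wrong: lithiation may occur at the less hindered position ortho to the MOM ether only, or remain incomplete, giving regioisomeric aldehyde.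
- Fallback: it sets out from 2 and rejoins at 7. LiN(iPr)2 at −78 °C removes the proton between bromine and the MOM ether, and DMF gives 2-bromo-6-(methoxymethoxy)benzaldehyde F6. Negishi coupling (Pd2(dba)3, SPhos, DMF) with the alkylzinc iodide F7, made with zinc dust from commercial tert-butyl N-[(2R)-1-iodopropan-2-yl]carbamate, installs the side chain and gives 7.

**Step 17.**
- What may go wrong: the hindered oxygen may also be sulfonylated, both oxygens may react, or the hydroquinone may reoxidise before it reacts.
- Fallback: it sets out from 27 and rejoins at 29. A bulky silyl chloride (TBSCl, imidazole) marks the exposed C4 oxygen and gives the mono-TBS ether F8. MOM protection of the hindered naphthol (NaH, MOMCl) gives the fully protected binaphthyl F9, Bu4NF frees the C4 naphthol F10, and PhNTf2/Et3N gives 29.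

## Further compounds

F1 | step 21 | 4,5'-bis{3-acetyl-2-[(2R)-2-(tert-butoxycarbonylamino)propyl]-4-(methoxymethoxy)phenyl}-8,8'-dimethoxy-1,1'-bis(methoxymethoxy)-6,6'-dimethyl-2,2'-binaphthalene | COCOc1c(-c3cc(-c5ccc(OCOC)c(C(C)=O)c5C[C@@H](C)NC(=O)OC(C)(C)C)c4cc(C)cc(OC)c4c3OCOC)ccc2c(-c3ccc(OCOC)c(C(C)=O)c3C[C@@H](C)NC(=O)OC(C)(C)C)c(C)cc(OC)c12
F2 | step 21 | 4,5'-bis[(3R)-8-(methoxymethoxy)-1,3-dimethyl-3,4-dihydroisoquinolin-5-yl]-8,8'-dimethoxy-1,1'-bis(methoxymethoxy)-6,6'-dimethyl-2,2'-binaphthalene | COCOc1c(-c3cc(-c5ccc(OCOC)c6c5C[C@@H](C)N=C6C)c4cc(C)cc(OC)c4c3OCOC)ccc2c(-c3ccc(OCOC)c4c3C[C@@H](C)N=C4C)c(C)cc(OC)c12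
F3 | step 21 | tetrakis(methoxymethyl) ether of 32 | COCOc1c(-c3cc(-c5ccc(OCOC)c6c5C[C@@H](C)N[C@@H]6C)c4cc(C)cc(OC)c4c3OCOC)ccc2c(-c3ccc(OCOC)c4c3C[C@@H](C)N[C@@H]4C)c(C)cc(OC)c12
F4 | step 20 | 4,5'-bis{2-[(2R)-2-aminopropyl]-4-hydroxy-3-(1-methoxyethyl)phenyl}-8,8'-dimethoxy-6,6'-dimethyl-[2,2'-binaphthalene]-1,1'-diol | COc1cc(C)cc2c(-c3ccc(O)c(C(C)OC)c3C[C@@H](C)N)cc(-c3ccc4c(-c5ccc(O)c(C(C)OC)c5C[C@@H](C)N)c(C)cc(OC)c4c3O)c(O)c12
F5 | step 19 | 8,8'-dimethoxy-1,1'-bis(methoxymethoxy)-6,6'-dimethyl-4,5'-bis(4,4,5,5-tetramethyl-1,3,2-dioxaborolan-2-yl)-2,2'-binaphthalene | COCOc1c(-c3cc(B5OC(C)(C)C(C)(C)O5)c4cc(C)cc(OC)c4c3OCOC)ccc2c(B3OC(C)(C)C(C)(C)O3)c(C)cc(OC)c12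
F6 | step 3 | 2-bromo-6-(methoxymethoxy)benzaldehyde | COCOc1cccc(Br)c1C=O
F7 | step 3 | [(2R)-2-(tert-butoxycarbonylamino)propyl]zinc iodide | C[C@H](C[Zn]I)NC(=O)OC(C)(C)C
F8 | step 17 | 5'-bromo-4-[(tert-butyldimethylsilyl)oxy]-8,8'-dimethoxy-1'-(methoxymethoxy)-6,6'-dimethyl-[2,2'-binaphthalen]-1-ol | COCOc1c(-c3cc(O[Si](C)(C)C(C)(C)C)c4cc(C)cc(OC)c4c3O)ccc2c(Br)c(C)cc(OC)c12
F9 | step 17 | {[5'-bromo-8,8'-dimethoxy-1,1'-bis(methoxymethoxy)-6,6'-dimethyl-[2,2'-binaphthalen]-4-yl]oxy}(tert-butyl)dimethylsilane | COCOc1c(-c3cc(O[Si](C)(C)C(C)(C)C)c4cc(C)cc(OC)c4c3OCOC)ccc2c(Br)c(C)cc(OC)c12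
F10 | step 17 | 5'-bromo-8,8'-dimethoxy-1,1'-bis(methoxymethoxy)-6,6'-dimethyl-[2,2'-binaphthalen]-4-ol | COCOc1c(-c3cc(O)c4cc(C)cc(OC)c4c3OCOC)ccc2c(Br)c(C)cc(OC)c12
A1 | alternative 1 | fully benzyl-protected binaphthyl with an acetate at C8 and a methyl ester at C6 of ring A | CC(=O)Oc1cc(C(=O)OC)cc2c(-c3ccc(OCc4ccccc4)c4c3C[C@@H](C)N(Cc3ccccc3)[C@@H]4C)cc(-c3ccc4c(-c5ccc(OCc6ccccc6)c6c5C[C@@H](C)N(Cc5ccccc5)[C@@H]6C)c(C)cc(OC)c4c3OCc3ccccc3)c(OCc3ccccc3)c12
A2 | alternative 1 | (3E)-3-(methoxycarbonyl)-4-(teraryl)but-3-enoic acid, the half-ester precursor of A1 | OC(=O)C/C(C(=O)OC)=C\c1cc(OCc2ccccc2)c(-c2ccc3c(-c4ccc(OCc5ccccc5)c5c4C[C@@H](C)N(Cc4ccccc4)[C@@H]5C)c(C)cc(OC)c3c2OCc2ccccc2)cc1-c1ccc(OCc2ccccc2)c2c1C[C@@H](C)N(Cc1ccccc1)[C@@H]2C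
A3 | alternative 2 | bis(8-boryl-N-Boc-tetrahydroisoquinoline) with naphthol benzyl ethers | COc1cc(C)cc2c(-c3ccc(B5OC(C)(C)C(C)(C)O5)c4c3C[C@@H](C)N(C(=O)OC(C)(C)C)[C@@H]4C)cc(-c3ccc4c(-c5ccc(B7OC(C)(C)C(C)(C)O7)c6c5C[C@@H](C)N(C(=O)OC(C)(C)C)[C@@H]6C)c(C)cc(OC)c4c3OCc3ccccc3)c(OCc3ccccc3)c12
A4 | alternative 2 | binaphthyl bis(N-Boc nitrogen-tethered 1,7-diyne) with terminal alkynylboronates | COc1cc(C)cc2c(C#CC[C@@H](C)N(C(=O)OC(C)(C)C)[C@H](C)C#CB3OC(C)(C)C(C)(C)O3)cc(-c3ccc4c(C#CC[C@@H](C)N(C(=O)OC(C)(C)C)[C@H](C)C#CB5OC(C)(C)C(C)(C)O5)c(C)cc(OC)c4c3OCc3ccccc3)c(OCc3ccccc3)c12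
A5 | alternative 3 | benzyl-protected target with the C1 hydroxyl of ring A free | COc1cc(C)cc2c(-c3ccc(OCc4ccccc4)c4c3C[C@@H](C)N(Cc3ccccc3)[C@@H]4C)cc(-c3ccc4c(-c5ccc(OCc6ccccc6)c6c5C[C@@H](C)N(Cc5ccccc5)[C@@H]6C)c(C)cc(OC)c4c3OCc3ccccc3)c(O)c12
A6 | alternative 3 | methyl 2-{[(1R,3R)-2-benzyl-8-(benzyloxy)-1,3-dimethyl-1,2,3,4-tetrahydroisoquinolin-5-yl]methyl}-6-methoxy-4-methylbenzoate | COC(=O)c1c(OC)cc(C)cc1Cc1ccc(OCc2ccccc2)c2c1C[C@@H](C)N(Cc1ccccc1)[C@@H]2C
A7 | alternative 3 | ring B 2-[1-(phenylsulfinyl)ethenyl]naphthalene carrying its benzylated isoquinoline | C=C(c1ccc2c(-c3ccc(OCc4ccccc4)c4c3C[C@@H](C)N(Cc3ccccc3)[C@@H]4C)c(C)cc(OC)c2c1OCc1ccccc1)S(=O)c1ccccc1
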